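**Retrosynthetic overview**
1. Target ← site-selective acetylation of a 2α,3α-diol ← cis-dihydroxylation of a Δ2 olefin; C8 methyl and Δ7 ← Stille methylation of the kinetic enol triflate of a C8 ketone.
2. Ring B ← one-carbon ring expansion of a trans-hydrindanone: semipinacol 1,2-shift of the quaternary C10 from C8 to C9 in a β-hydroxy selenide, whose α-selenoalkyllithium precursor brings in the whole C9–C15 side chain.
3. Ring A ← ring-closing metathesis (C2=C3) of a 2-allyl-3-(1,1-dimethylallyl)cyclopentanone ← enantioselective conjugate reverse prenylation of 2-methylcyclopent-2-enone with enolate allylation (sets C5 and C10).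
4. Side chain (C13) ← copper-catalysed asymmetric conjugate addition of an acetal Grignard reagent to methyl crotonate.
5. Ring order: purchased cyclopentenone → ring A (metathesis) → ring B (five- to six-membered expansion).

Assumption: the catalyst enantiomers in steps 2 and 4 (IDPi acid, Tol-BINAP) are those that give the drawn configurations.

Step 1
Reactants: 1 (3-methylbut-2-en-1-yl)magnesium chloride
Product: 2 trimethyl(3-methylbut-2-en-1-yl)silane
Conditions: Me3SiCl, THF, 0 to 25 °C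
Reagents that add atoms: chlorotrimethylsilane, C[Si](C)(C)Cl
Why: Electrophilic silylation of the allylic Grignard reagent at its less hindered primary terminus gives the prenylsilane, and no stereocentre is formed.

Step 2
Reactants: 3 2-methylcyclopent-2-en-1-one, 2 trimethyl(3-methylbut-2-en-1-yl)silane, 4 3-bromoprop-1-ene
Product: 7 (2S,3S)-2-methyl-3-(2-methylbut-3-en-2-yl)-2-(prop-2-en-1-yl)cyclopentan-1-one, via silyl enol ether 5 (not isolated), via lithium enolate 6 (not isolated)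
Conditions: IDPi acid (confined chiral imidodiphosphorimidate, 2 mol %) of the enantiomeric series that gives (3S)-5, PhMe, −60 °C; then MeLi, THF, 0 °C; then 4, DMPU, −78 to 0 °C
Reagents that add atoms: none
Why: Proposed new method: an enantioselective Hosomi–Sakurai conjugate reverse prenylation in which the chiral acid is silylated by 2, the resulting silylium ion pair O-silylates enone 3, and the prenylsilane attacks the β-carbon through its γ-carbon (SE2′) inside the chiral anion pocket to set the ring C3 centre as S while silyl transfer releases silyl enol ether 5 and the catalyst, the closest known reaction types being the TiCl4-promoted racemic Hosomi–Sakurai conjugate allylation and silylium counteranion-directed Mukaiyama–Michael additions; MeLi then unmasks the regiodefined enolate 6, which is allylated anti to the bulky 1,1-dimethylallyl group to give the trans quaternary centre (2S).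

Step 3
Reactants: 7 (2S,3S)-2-methyl-3-(2-methylbut-3-en-2-yl)-2-(prop-2-en-1-yl)cyclopentan-1-one
Product: 8 (3aS,7aS)-4,4,7a-trimethyl-2,3,3a,4,7,7a-hexahydro-1H-inden-1-one
Conditions: second-generation Grubbs catalyst RuCl2(=CHPh)(H2IMes)(PCy3) (3 mol %), CH2Cl2, 40 °C
Reagents that add atoms: none
Why: Ring-closing metathesis of the two terminal olefins closes ring A as a cyclohexene carrying the gem-dimethyl carbon and locks the trans ring fusion already fixed in 7, with no new stereocentre.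

Step 4
Reactants: 9 2-(2-bromoethyl)-1,3-dioxolane, 10 methyl (2E)-but-2-enoate
Product: 13 (3S)-5-(1,3-dioxolan-2-yl)-3-methylpentanoic acid, via Grignard reagent 11 (not isolated), via methyl ester 12 (not isolated)
Conditions: Mg, THF, 30 °C; then 10, CuI (copper monoiodide, 2 mol %), Tol-BINAP (3 mol %) of the appropriate handedness for (3S)-12, t-BuOMe, −40 °C; then LiOH, MeOH/H2O, 25 °C; HCl to pH 4
Reagents that add atoms: lithium hydroxide, [Li+].[OH-]
Why: Copper-catalysed asymmetric conjugate addition of the Grignard reagent to the crotonate sets the 3S centre (C13 of the target) under ligand control, and saponification masks the ester as a carboxylate for the organolithium step.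

Step 5
Reactants: 13 (3S)-5-(1,3-dioxolan-2-yl)-3-methylpentanoic acid
Product: 14 (3S)-3-methyl-6,6-bis(phenylselanyl)hexanoic acid
Conditions: PhSeH (2.2 equiv), BF3·OEt2, CH2Cl2, 0 °C
Reagents that add atoms: benzeneselenol, [SeH]c1ccccc1
Why: Lewis-acid transacetalisation of the dioxolane with the selenol gives the selenoacetal that serves as precursor of an α-selenoalkyllithium, leaving the stereocentre untouched.

Step 6
Reactants: 14 (3S)-3-methyl-6,6-bis(phenylselanyl)hexanoic acid, 8 (3aS,7aS)-4,4,7a-trimethyl-2,3,3a,4,7,7a-hexahydro-1H-inden-1-one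
Product: 17 methyl (3S)-6-[(1S,3aS,7aS)-1-hydroxy-4,4,7a-trimethyl-2,3,3a,4,7,7a-hexahydro-1H-inden-1-yl]-3-methyl-6-(phenylselanyl)hexanoate, via lithiated selenide 15 (not isolated), via hydroxy acid 16 (not isolated)
Conditions: NaH, THF, 0 °C; n-BuLi, −78 °C; 8, −78 to −40 °C; AcOH; then Me3SiCHN2, PhMe/MeOH, 0 °C
Reagents that add atoms: trimethylsilyldiazomethane, C[Si](C)(C)C=[N+]=[N-]
Why: Selenium–lithium exchange gives a weakly basic α-selenoalkyllithium (carboxylate protected as its sodium salt) that adds 1,2 to the hindered ketone from the face anti to the angular methyl, setting the carbinol centre as 1S while the selenium-bearing carbon forms as an inconsequential epimer mixture, and the acid is then re-esterified.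

Step 7
Reactants: 17 methyl (3S)-6-[(1S,3aS,7aS)-1-hydroxy-4,4,7a-trimethyl-2,3,3a,4,7,7a-hexahydro-1H-inden-1-yl]-3-methyl-6-(phenylselanyl)hexanoate
Product: 20 methyl (3S)-3-methyl-5-[(1R,4aS,8aS)-5,5,8a-trimethyl-2-oxo-1,2,3,4,4a,5,8,8a-octahydronaphthalen-1-yl]pentanoate, via selenonium triflate 18 (not isolated), via axial epimer 19 (not isolated)
Conditions: MeOTf, 2,6-di-tert-butyl-4-methylpyridine, CH2Cl2, −40 to 25 °C; NaHCO3 work-up; then DBU (0.2 equiv), CH2Cl2, 25 °C
Reagents that add atoms: none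
Why: Semipinacol ring enlargement of a β-hydroxy selenide, in which Se-methylation makes selenium a leaving group and the anti-periplanar, more electron-rich quaternary ring carbon C10 shifts with retention from the carbinol carbon to the selenium-bearing carbon, forming the C9–C10 bond, ring B and the C8 ketone, after which DBU equilibrates the enolisable C9 centre to the equatorial side chain (1R).

Step 8
Reactants: 20 methyl (3S)-3-methyl-5-[(1R,4aS,8aS)-5,5,8a-trimethyl-2-oxo-1,2,3,4,4a,5,8,8a-octahydronaphthalen-1-yl]pentanoate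
Product: 22 methyl (3S)-3-methyl-5-[(1R,4aS,8aS)-5,5,8a-trimethyl-2-{[(trifluoromethyl)sulfonyl]oxy}-1,4,4a,5,8,8a-hexahydronaphthalen-1-yl]pentanoate, via potassium enolate 21 (not isolated)
Conditions: KN(SiMe3)2, THF, −78 °C; PhNTf2, −78 to 0 °C; NH4Cl work-up
Reagents that add atoms: N-phenylbis(trifluoromethanesulfonimide), O=S(=O)(N(c1ccccc1)S(=O)(=O)C(F)(F)F)C(F)(F)F
Why: Kinetic deprotonation at the unhindered C7 methylene (the C9 methine beside the quaternary carbon is far slower and the ester less acidic) followed by O-sulfonylation gives the Δ7 enol triflate regioselectively without touching any stereocentre.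

Step 9
Reactants: 22 methyl (3S)-3-methyl-5-[(1R,4aS,8aS)-5,5,8a-trimethyl-2-{[(trifluoromethyl)sulfonyl]oxy}-1,4,4a,5,8,8a-hexahydronaphthalen-1-yl]pentanoate
Product: 23 methyl (3S)-5-[(1R,4aR,6S,7R,8aS)-6,7-dihydroxy-5,5,8a-trimethyl-2-{[(trifluoromethyl)sulfonyl]oxy}-1,4,4a,5,6,7,8,8a-octahydronaphthalen-1-yl]-3-methylpentanoate
Conditions: OsO4 (2 mol %), NMO (1.3 equiv), acetone/H2O, 20 °C
Reagents that add atoms: N-methylmorpholine N-oxide, C[N+]1([O-])CCOCC1; water, O; osmium tetroxide (catalytic oxygen carrier), O=[Os](=O)(=O)=O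
Why: Catalytic osmium tetroxide cis-dihydroxylation attacks only the electron-rich Δ2 olefin and not the electron-poor enol triflate, from the α-face opposite the axial C10 and C4 methyl groups, which sets the 2α,3α-diol (6S,7R).

Step 10
Reactants: 23 methyl (3S)-5-[(1R,4aR,6S,7R,8aS)-6,7-dihydroxy-5,5,8a-trimethyl-2-{[(trifluoromethyl)sulfonyl]oxy}-1,4,4a,5,6,7,8,8a-octahydronaphthalen-1-yl]-3-methylpentanoate
Product: 24 methyl (3S)-5-[(1S,4aR,6S,7R,8aR)-6,7-dihydroxy-2,5,5,8a-tetramethyl-1,4,4a,5,6,7,8,8a-octahydronaphthalen-1-yl]-3-methylpentanoate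
Conditions: SnMe4, Pd(PPh3)4 (5 mol %), LiCl, DMF, 80 °C
Reagents that add atoms: tetramethylstannane, C[Sn](C)(C)C
Why: Stille cross-coupling of the vinyl triflate with tetramethyltin on zerovalent palladium installs the C8 methyl with the Δ7 double bond fixed in place, tolerating the free diol and the ester and touching no stereocentre.

Step 11
Reactants: 24 methyl (3S)-5-[(1S,4aR,6S,7R,8aR)-6,7-dihydroxy-2,5,5,8a-tetramethyl-1,4,4a,5,6,7,8,8a-octahydronaphthalen-1-yl]-3-methylpentanoate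
Product: 25 methyl (3S)-5-[(1S,4aR,6S,7R,8aR)-7-acetyloxy-6-hydroxy-2,5,5,8a-tetramethyl-1,4,4a,5,6,7,8,8a-octahydronaphthalen-1-yl]-3-methylpentanoate
Conditions: Ac2O (1.1 equiv), pyridine, CH2Cl2, 0 °C
Reagents that add atoms: acetic anhydride, CC(=O)OC(C)=O
Why: Site-selective acylation, because the equatorial C2 hydroxyl reacts much faster than the axial, neopentyl C3 hydroxyl beside the gem-dimethyl carbon, giving the 2α-acetate with both stereocentres retained.

**Compound list**
1 | (3-methylbut-2-en-1-yl)magnesium chloride | CC(C)=CC[Mg]Cl | starting material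
2 | trimethyl(3-methylbut-2-en-1-yl)silane | CC(C)=CC[Si](C)(C)C | intermediate
3 | 2-methylcyclopent-2-en-1-one | CC1=CCCC1=O | starting material
4 | 3-bromoprop-1-ene | C=CCBr | starting material
5 | trimethyl{[(3S)-2-methyl-3-(2-methylbut-3-en-2-yl)cyclopent-1-en-1-yl]oxy}silane | C[Si](C)(C)OC1=C(C)[C@H](C(C)(C)C=C)CC1 | intermediate
6 | lithium (3S)-2-methyl-3-(2-methylbut-3-en-2-yl)cyclopent-1-en-1-olate | [Li+].[O-]C1=C(C)[C@H](C(C)(C)C=C)CC1 | intermediate
7 | (2S,3S)-2-methyl-3-(2-methylbut-3-en-2-yl)-2-(prop-2-en-1-yl)cyclopentan-1-one | O=C1CC[C@@H](C(C)(C)C=C)[C@]1(C)CC=C | intermediate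
8 | (3aS,7aS)-4,4,7a-trimethyl-2,3,3a,4,7,7a-hexahydro-1H-inden-1-one | O=C1CC[C@H]2C(C)(C)C=CC[C@]12C | intermediate
9 | 2-(2-bromoethyl)-1,3-dioxolane | BrCCC1OCCO1 | starting material
10 | methyl (2E)-but-2-enoate | C/C=C/C(=O)OC | starting material
11 | [2-(1,3-dioxolan-2-yl)ethyl]magnesium bromide | Br[Mg]CCC1OCCO1 | intermediate
12 | methyl (3S)-5-(1,3-dioxolan-2-yl)-3-methylpentanoate | COC(=O)C[C@@H](C)CCC1OCCO1 | intermediate
13 | (3S)-5-(1,3-dioxolan-2-yl)-3-methylpentanoic acid | OC(=O)C[C@@H](C)CCC1OCCO1 | intermediate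
14 | (3S)-3-methyl-6,6-bis(phenylselanyl)hexanoic acid | OC(=O)C[C@@H](C)CCC([Se]c1ccccc1)[Se]c1ccccc1 | intermediate
15 | sodium (3S)-6-lithio-3-methyl-6-(phenylselanyl)hexanoate | [Na+].[Li+].[O-]C(=O)C[C@@H](C)CC[CH-][Se]c1ccccc1 | intermediate
16 | (3S)-6-[(1S,3aS,7aS)-1-hydroxy-4,4,7a-trimethyl-2,3,3a,4,7,7a-hexahydro-1H-inden-1-yl]-3-methyl-6-(phenylselanyl)hexanoic acid (both C6 epimers) | OC(=O)C[C@@H](C)CCC([Se]c1ccccc1)[C@]3(O)CC[C@H]2C(C)(C)C=CC[C@]32C | intermediate
17 | methyl (3S)-6-[(1S,3aS,7aS)-1-hydroxy-4,4,7a-trimethyl-2,3,3a,4,7,7a-hexahydro-1H-inden-1-yl]-3-methyl-6-(phenylselanyl)hexanoate (both C6 epimers) | COC(=O)C[C@@H](C)CCC([Se]c1ccccc1)[C@]3(O)CC[C@H]2C(C)(C)C=CC[C@]32C | intermediate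
18 | Se-methyl selenonium trifluoromethanesulfonate of 17 | COC(=O)C[C@@H](C)CCC([Se+](C)c1ccccc1)[C@]3(O)CC[C@H]2C(C)(C)C=CC[C@]32C.[O-]S(=O)(=O)C(F)(F)F | intermediate
19 | methyl (3S)-3-methyl-5-[(1S,4aS,8aS)-5,5,8a-trimethyl-2-oxo-1,2,3,4,4a,5,8,8a-octahydronaphthalen-1-yl]pentanoate (axial side chain) | COC(=O)C[C@@H](C)CC[C@@H]1C(=O)CC[C@H]2C(C)(C)C=CC[C@]12C | intermediate
20 | methyl (3S)-3-methyl-5-[(1R,4aS,8aS)-5,5,8a-trimethyl-2-oxo-1,2,3,4,4a,5,8,8a-octahydronaphthalen-1-yl]pentanoate | COC(=O)C[C@@H](C)CC[C@H]1C(=O)CC[C@H]2C(C)(C)C=CC[C@]12C | intermediate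
21 | potassium (1R,4aS,8aS)-1-[(3S)-5-methoxy-3-methyl-5-oxopentyl]-5,5,8a-trimethyl-1,4,4a,5,8,8a-hexahydronaphthalen-2-olate | [K+].COC(=O)C[C@@H](C)CC[C@H]1C([O-])=CC[C@H]2C(C)(C)C=CC[C@]12C | intermediate
22 | methyl (3S)-3-methyl-5-[(1R,4aS,8aS)-5,5,8a-trimethyl-2-{[(trifluoromethyl)sulfonyl]oxy}-1,4,4a,5,8,8a-hexahydronaphthalen-1-yl]pentanoate | COC(=O)C[C@@H](C)CC[C@H]1C(OS(=O)(=O)C(F)(F)F)=CC[C@H]2C(C)(C)C=CC[C@]12C | intermediate
23 | methyl (3S)-5-[(1R,4aR,6S,7R,8aS)-6,7-dihydroxy-5,5,8a-trimethyl-2-{[(trifluoromethyl)sulfonyl]oxy}-1,4,4a,5,6,7,8,8a-octahydronaphthalen-1-yl]-3-methylpentanoate | COC(=O)C[C@@H](C)CC[C@H]1C(OS(=O)(=O)C(F)(F)F)=CC[C@H]2C(C)(C)[C@H](O)[C@H](O)C[C@]12C | intermediate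
24 | methyl (3S)-5-[(1S,4aR,6S,7R,8aR)-6,7-dihydroxy-2,5,5,8a-tetramethyl-1,4,4a,5,6,7,8,8a-octahydronaphthalen-1-yl]-3-methylpentanoate | COC(=O)C[C@@H](C)CC[C@H]1C(C)=CC[C@H]2C(C)(C)[C@H](O)[C@H](O)C[C@]12C | intermediate
25 | methyl (3S)-5-[(1S,4aR,6S,7R,8aR)-7-acetyloxy-6-hydroxy-2,5,5,8a-tetramethyl-1,4,4a,5,6,7,8,8a-octahydronaphthalen-1-yl]-3-methylpentanoate (CNP0571009.1) | COC(=O)C[C@@H](C)CC[C@H]1C(C)=CC[C@H]2C(C)(C)[C@H](O)[C@H](OC(C)=O)C[C@]12C | target

**Step count and risks**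
Total step count: 11. Longest linear sequence: 9 steps (steps 1, 2, 3, 6, 7, 8, 9, 10, 11); the side-chain branch (steps 4, 5) joins at step 6.

Step 2 (proposed new method) may give low enantioselectivity or competing 1,2- or α-attack. The fallback sets out from 3 (with 2 and 4) and comes back at 8, using known chemistry. Catalytic HNTf2, which forms Me3SiNTf2 with 2, promotes the racemic Hosomi–Sakurai addition to give racemic silyl enol ether F1. MeLi converts it into racemic lithium enolate F2, and allyl bromide gives racemic trans ketone F3. Ring-closing metathesis under the step 3 conditions gives racemic hydrindenone F4, which is resolved by preparative chiral-phase supercritical-fluid chromatography to deliver 8.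

Step 7 (ring expansion) may suffer from oxirane formation, from migration of the C7 methylene instead of the quaternary C10, and from only a modest equatorial preference at C9 (the minor epimer would be recycled through DBU). The fallback sets out from 17 and comes back at 20. H2O2 with pyridine oxidises 17 to selenoxide F5, which undergoes syn-elimination to (E)-allylic alcohol F6. Hydroxyl-directed epoxidation with VO(acac)2 and t-BuOOH, which leaves the Δ2 olefin alone, gives epoxy alcohol F7. BF3·OEt2 then triggers the epoxy-alcohol semipinacol shift of the quaternary carbon to give β-hydroxy ketone F8. Dehydration with p-TsOH gives exocyclic enone F9, and conjugate reduction with [(Ph3P)CuH]6 followed by DBU equilibration gives 20.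

Step 11 (mono-acetylation) may give the diacetate or the 3-acetate. The fallback sets out from 24 and comes back at 25. Bu2SnO in refluxing toluene with water removal gives dibutylstannylene acetal F10, which AcCl at 0 °C acylates selectively at the equatorial C2 oxygen; aqueous work-up gives 25.

Further compounds
F1 | step 2 | racemic trimethyl{[2-methyl-3-(2-methylbut-3-en-2-yl)cyclopent-1-en-1-yl]oxy}silane | C[Si](C)(C)OC1=C(C)[C@H](C(C)(C)C=C)CC1.C[Si](C)(C)OC1=C(C)[C@@H](C(C)(C)C=C)CC1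
F2 | step 2 | racemic lithium 2-methyl-3-(2-methylbut-3-en-2-yl)cyclopent-1-en-1-olate | [Li+].[O-]C1=C(C)[C@H](C(C)(C)C=C)CC1.[Li+].[O-]C1=C(C)[C@@H](C(C)(C)C=C)CC1
F3 | step 2 | racemic trans-2-methyl-3-(2-methylbut-3-en-2-yl)-2-(prop-2-en-1-yl)cyclopentan-1-one | O=C1CC[C@@H](C(C)(C)C=C)[C@]1(C)CC=C.O=C1CC[C@H](C(C)(C)C=C)[C@@]1(C)CC=C
F4 | step 2 | racemic trans-4,4,7a-trimethyl-2,3,3a,4,7,7a-hexahydro-1H-inden-1-one | O=C1CC[C@H]2C(C)(C)C=CC[C@]12C.O=C1CC[C@@H]2C(C)(C)C=CC[C@@]12C
F5 | step 7 | methyl (3S)-6-[(1S,3aS,7aS)-1-hydroxy-4,4,7a-trimethyl-2,3,3a,4,7,7a-hexahydro-1H-inden-1-yl]-3-methyl-6-(phenylseleninyl)hexanoate | COC(=O)C[C@@H](C)CCC([Se](=O)c1ccccc1)[C@]3(O)CC[C@H]2C(C)(C)C=CC[C@]32C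
F6 | step 7 | methyl (3S,5E)-6-[(1R,3aS,7aS)-1-hydroxy-4,4,7a-trimethyl-2,3,3a,4,7,7a-hexahydro-1H-inden-1-yl]-3-methylhex-5-enoate | COC(=O)C[C@@H](C)C/C=C/[C@]3(O)CC[C@H]2C(C)(C)C=CC[C@]32C
F7 | step 7 | methyl (3S)-4-{3-[(1S,3aS,7aS)-1-hydroxy-4,4,7a-trimethyl-2,3,3a,4,7,7a-hexahydro-1H-inden-1-yl]oxiran-2-yl}-3-methylbutanoate (trans-oxirane, both faces) | COC(=O)C[C@@H](C)CC4OC4[C@]3(O)CC[C@H]2C(C)(C)C=CC[C@]32C
F8 | step 7 | methyl (3S)-5-hydroxy-3-methyl-5-[(4aS,8aS)-5,5,8a-trimethyl-2-oxo-1,2,3,4,4a,5,8,8a-octahydronaphthalen-1-yl]pentanoate | COC(=O)C[C@@H](C)CC(O)C1C(=O)CC[C@H]2C(C)(C)C=CC[C@]12C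
F9 | step 7 | methyl (3S)-3-methyl-5-[(4aS,8aS)-5,5,8a-trimethyl-2-oxo-3,4,4a,5,8,8a-hexahydronaphthalen-1(2H)-ylidene]pentanoate | COC(=O)C[C@@H](C)CC=C1C(=O)CC[C@H]2C(C)(C)C=CC[C@]12C
F10 | step 11 | 6,7-O-dibutylstannylene acetal of 24 | COC(=O)C[C@@H](C)CC[C@H]1C(C)=CC[C@H]2C(C)(C)[C@H](O[Sn]3(CCCC)CCCC)[C@H](O3)C[C@]12C
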